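The A ring is a 2,6-dimethoxyhydroquinone whose O1 and 6-OH are para, and C2–C3–C4 of ring C sits at the oxidation level of a cinnamaldehyde, so the target is an isomer of the sum of two commercial compounds. The route rests on disconnecting O1–C2 and C4–C4a. C2v-symmetric 2,6-dimethoxy-1,4-benzoquinone is photo-acylated at its only kind of ring C–H (future C4a) by (E)-3,4-dimethoxycinnamaldehyde. The hydroquinone OH unveiled ortho to the new enone (future O1) is then closed onto C2 in the same flask by a chiral bifunctional catalyst, which sets the single stereocentre. No protecting group or redox adjustment is needed.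

Key step: step 1

Assumption: the quinidine-derived bifunctional thiourea is taken to deliver the phenoxide to the Si face of C-β of the (E)-enone, which gives 2S. Should the sense of induction on this substrate be the opposite, its quinine-derived pseudoenantiomer is used under otherwise identical conditions. Compounds 1 and 2 are taken to be catalogue chemicals.

Step 1
Reactants: 1 2,6-dimethoxy-1,4-benzoquinone; 2 (E)-3-(3,4-dimethoxyphenyl)prop-2-enal
Product: 4 (2S)-2-(3,4-dimethoxyphenyl)-6-hydroxy-5,7-dimethoxychroman-4-one (target), via acylhydroquinone chalcone 3 (not isolated)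
Conditions: 1 (1 equiv), 2 (2 equiv), hν (420 nm LEDs), degassed PhCl, 25 °C; then light off, quinidine-derived bifunctional thiourea (9-amino-9-deoxy-epi-quinidine 3,5-bis(trifluoromethyl)phenyl thiourea, 10 mol%), −20 °C, same flask
Reagents that add atoms: none
Why: Visible-light excitation of 1 gives a triplet quinone that abstracts the formyl hydrogen of 2; the resulting enoyl radical adds to a ring CH carbon of ground-state 1 and hydrogen return with tautomerisation gives acylhydroquinone 3 (C4–C4a bond), after which, with the light off, the quinuclidine of the catalyst deprotonates the 2'-OH while its thiourea hydrogen-bonds the enone carbonyl and the phenoxide adds to C-β (O1–C2 bond). The closest known reaction types are the photo-Friedel–Crafts (Klinger–Kolbe) acylation of 1,4-quinones by aldehydes, which accepts α,β-unsaturated aldehydes, and the organocatalytic, chalcone-isomerase-like cyclisation of 2'-hydroxychalcones. The pyranone ring closes in 6-endo-trig mode by intramolecular oxa-Michael addition. C2 is set under catalyst control at low temperature: the ion-paired phenoxide is delivered to the Si face of C-β of the (E)-enone, which corresponds to 2S. Site selectivity is secured by the C2v symmetry of 1, whose two ring C–H positions are equivalent and both ortho to the C4 carbonyl oxygen, so that only this oxygen can reach the enone and the oxygen flanked by the two methoxy groups is left as the free 6-OH; the nucleophilic acyl radical should prefer the ring carbon to the carbonyl oxygen, and the reagent-free first stage leaves nothing that interferes with the catalyst. The step is an isomerising union of 1 and 2 and gives no co-product.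

Compound list
1 | 2,6-dimethoxy-1,4-benzoquinone | COC1=CC(=O)C=C(OC)C1=O | starting material
2 | (E)-3-(3,4-dimethoxyphenyl)prop-2-enal (3,4-dimethoxycinnamaldehyde) | COc1ccc(/C=C/C=O)cc1OC | starting material
3 | (E)-1-(2,5-dihydroxy-4,6-dimethoxyphenyl)-3-(3,4-dimethoxyphenyl)prop-2-en-1-one | COc1ccc(/C=C/C(=O)c2c(O)cc(OC)c(O)c2OC)cc1OC | intermediate
4 | (2S)-2-(3,4-dimethoxyphenyl)-6-hydroxy-5,7-dimethoxychroman-4-one | COc1ccc([C@@H]2CC(=O)c3c(cc(OC)c(O)c3OC)O2)cc1OC | target

Total step count: 1. Longest linear sequence: 1 step.

Steps most likely to fail: the route has a single step, so step 1 is the only entry.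

Step 1. Two processes may defeat it.
- Inefficient acylation: the electron-rich quinone may abstract hydrogen sluggishly. Its excited state may also be quenched unproductively by charge transfer from the dimethoxyphenyl ring or by energy transfer to the cinnamoyl chromophore, which causes E/Z isomerisation of the enal. [2+2] (Paternò–Büchi) cycloaddition and in-cage O-acylation may compete.
- Loss of enantiocontrol: light-induced or uncatalysed background cyclisation may occur before the catalyst is added. E/Z scrambling of the enone, weak facial discrimination on an unactivated enone, or retro-oxa-Michael opening of the product would also erode it.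

Fallback for step 1: a polar assembly of rings A and C in which the stereocentre is set by C–C bond formation instead of oxa-Michael addition. It sets out from 1 and comes back to the route at 4.
- Quinone 1 would be reduced (Na2S2O4, EtOAc/H2O) to 2,6-dimethoxybenzene-1,4-diol F1.
- Friedel–Crafts acetylation at its only free ring position (AcOH, BF3·OEt2, 80 °C) should give 1-(2,5-dihydroxy-4,6-dimethoxyphenyl)ethan-1-one F2.
- The non-chelated 5-OH would be benzylated (BnBr, K2CO3, acetone) to 1-[5-(benzyloxy)-2-hydroxy-4,6-dimethoxyphenyl]ethan-1-one F3.
- Condensation with DMF dimethyl acetal (toluene, 90 °C) should give the enaminone (E)-1-[5-(benzyloxy)-2-hydroxy-4,6-dimethoxyphenyl]-3-(dimethylamino)prop-2-en-1-one F4.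
- Acid (HCl, CH2Cl2) would close it to 6-(benzyloxy)-5,7-dimethoxy-4H-chromen-4-one F5.
- Pd(II)/pyridine-oxazoline-catalysed asymmetric conjugate addition of 3,4-dimethoxyphenylboronic acid (Pd(OCOCF3)2, t-BuPyOx, NH4PF6, H2O, ClCH2CH2Cl, 60 °C) should give (2S)-6-(benzyloxy)-2-(3,4-dimethoxyphenyl)-5,7-dimethoxychroman-4-one F6. The ligand enantiomer is the one that gives 2S, expected by analogy with cyclic enones to be the (R)-ligand.
- Hydrogenolysis (H2, Pd/C, EtOAc) would then give 4.

Further compounds
F1 | step 1 | 2,6-dimethoxybenzene-1,4-diol | COc1cc(O)cc(OC)c1O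
F2 | step 1 | 1-(2,5-dihydroxy-4,6-dimethoxyphenyl)ethan-1-one | CC(=O)c1c(O)cc(OC)c(O)c1OC
F3 | step 1 | 1-[5-(benzyloxy)-2-hydroxy-4,6-dimethoxyphenyl]ethan-1-one | CC(=O)c1c(O)cc(OC)c(OCc2ccccc2)c1OC
F4 | step 1 | (E)-1-[5-(benzyloxy)-2-hydroxy-4,6-dimethoxyphenyl]-3-(dimethylamino)prop-2-en-1-one | CN(C)/C=C/C(=O)c1c(O)cc(OC)c(OCc2ccccc2)c1OC
F5 | step 1 | 6-(benzyloxy)-5,7-dimethoxy-4H-chromen-4-one | O=c1ccoc2cc(OC)c(OCc3ccccc3)c(OC)c12
F6 | step 1 | (2S)-6-(benzyloxy)-2-(3,4-dimethoxyphenyl)-5,7-dimethoxychroman-4-one | COc1ccc([C@@H]2CC(=O)c3c(cc(OC)c(OCc4ccccc4)c3OC)O2)cc1OC
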